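**Plan**

1. Retrosynthesis (pyran numbering O1, C2‑Me, C3‑CH2OH, C4, C5‑CO2Me, C6): the three silyl ethers are cut first. Next comes the C4–CH2 bond of the acetate arm, by conjugate addition–elimination (SN2′) of the enolate of hydroxytyrosyl acetate. Last come the ring bonds C4–C5 and C5–C6, which takes the ester‑bearing carbon C5 out of the ring and leaves a trans‑2,3‑disubstituted 2,3‑dihydrofuran, itself traced to an Evans syn‑aldol adduct.
2. Forward order of rings: the five‑membered O‑ring is made first (lactol, then enol ether). A bromo(methoxycarbonyl)carbene carbon is then inserted into its C=C bond, so that the five‑membered ring grows to the six‑membered pyran, obtained as a 2‑methoxy‑5,6‑dihydro‑2H‑pyran‑3‑carboxylate. The arene arrives last with the side chain.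
3. Enabling feature: in the target O1 sits on the sp2 carbon C6 and the neighbouring C5 carries only the ester. C5 can therefore be a carbenoid carbon, and the O1 lone pair can push open the fused cyclopropane (C4–C6 bond) as bromide leaves C5.
4. Stereochemistry: C2 and C3 come from the auxiliary‑controlled aldol reaction and are carried through untouched. C4 is set by substrate control when the enolate adds anti to the C3 substituent.

Key step: step 9

Remark on the chemistry: TBS = tert‑butyldimethylsilyl. Lactol 13 and acetal 21 are carried on as mixtures of epimers at the (hemi)acetal carbon, which becomes sp2 in steps 6 and 11. That carbon, the ozonide carbon of 11 and the cyclopropane carbons of 19 are left undefined in the SMILES.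

**Step 1**
Reactants: 1 (4S)‑4‑benzyl‑1,3‑oxazolidin‑2‑one; 2 pent‑4‑enoyl chloride
Product: 4 (4S)‑4‑benzyl‑3‑(pent‑4‑enoyl)‑1,3‑oxazolidin‑2‑one, via N‑lithio oxazolidinone 3 (not isolated)
Conditions: n‑BuLi, THF, −78 °C; then 2, −78 → 0 °C
Reagents that add atoms: none
Why: N‑acylation of the lithiated oxazolidinone with an acid chloride is the standard entry to Evans imides; no stereocentre is formed.

**Step 2**
Reactants: 4 (4S)‑4‑benzyl‑3‑(pent‑4‑enoyl)‑1,3‑oxazolidin‑2‑one; 5 acetaldehyde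
Product: 8 (4S)‑4‑benzyl‑3‑[(2S,3R)‑3‑hydroxy‑2‑(prop‑2‑en‑1‑yl)butanoyl]‑1,3‑oxazolidin‑2‑one, via Z‑dibutylboron enolate 6 (not isolated), via boron aldolate 7 (not isolated)
Conditions: Bu2BOTf, i‑Pr2NEt, CH2Cl2, −78 → 0 °C; then 5, −78 → 0 °C; pH 7 buffer, MeOH, H2O2, 0 °C
Reagents that add atoms: none
Why: Evans syn‑aldol reaction, in which the Z‑boron enolate reacts through a closed chair transition state on the enolate face not shielded by the benzyl group of the auxiliary, which should set both new centres (2S,3R).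

**Step 3**
Reactants: 8 (4S)‑4‑benzyl‑3‑[(2S,3R)‑3‑hydroxy‑2‑(prop‑2‑en‑1‑yl)butanoyl]‑1,3‑oxazolidin‑2‑one
Product: 9 (2R,3R)‑2‑(prop‑2‑en‑1‑yl)butane‑1,3‑diol
Conditions: LiBH4, MeOH (1 equiv), THF, 0 °C; aq NaOH work‑up
Reagents that add atoms: none
Why: Reductive cleavage of the imide with LiBH4 should give the 1,3‑diol and release the auxiliary without touching the alkene or epimerising the α‑centre (the descriptor changes only because the priorities change).

**Step 4**
Reactants: 9 (2R,3R)‑2‑(prop‑2‑en‑1‑yl)butane‑1,3‑diol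
Product: 10 (2R,3R)‑3‑(TBSO‑methyl)hex‑5‑en‑2‑ol
Conditions: TBSCl (1.05 equiv), imidazole, CH2Cl2, −20 → 0 °C
Reagents that add atoms: tert‑butyldimethylsilyl chloride, CC(C)(C)[Si](C)(C)Cl
Why: Selective monosilylation of a 1,3‑diol, the primary hydroxyl reacting much faster than the hindered secondary one.

**Step 5**
Reactants: 10 (2R,3R)‑3‑(TBSO‑methyl)hex‑5‑en‑2‑ol
Product: 13 (4R,5R)‑4‑(TBSO‑methyl)‑5‑methyloxolan‑2‑ol, via secondary ozonide 11 (not isolated), via hydroxy aldehyde 12 (not isolated)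
Conditions: O3, CH2Cl2, −78 °C; then PPh3, −78 °C → rt
Reagents that add atoms: ozone, [O-][O+]=O
Why: Ozonolysis with reductive work‑up gives the γ‑hydroxy aldehyde, which should close spontaneously to the five‑membered lactol; the two stereocentres are not involved.

**Step 6**
Reactants: 13 (4R,5R)‑4‑(TBSO‑methyl)‑5‑methyloxolan‑2‑ol
Product: 15 (2R,3R)‑3‑(TBSO‑methyl)‑2‑methyl‑2,3‑dihydrofuran, via anomeric mesylate 14 (not isolated)
Conditions: MsCl, Et3N (4 equiv), CH2Cl2, −40 °C → reflux; distillation or Et3N‑deactivated silica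
Reagents that add atoms: none
Why: Mesylation of the lactol and base‑induced loss of methanesulfonate (the usual dehydration of 2‑deoxy lactols to glycals) should give the enol ether, only one ring carbon carrying β‑hydrogens.

**Step 7**
Reactants: 16 methyl glycinate hydrochloride
Product: 17 methyl diazoacetate
Conditions: NaNO2, H2O/CH2Cl2, cat. H2SO4, −5 °C
Reagents that add atoms: sodium nitrite, [Na+].[O-]N=O
Why: Diazotisation of an α‑amino ester, the α‑diazonium ester losing a proton to give the stabilised diazo ester.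

**Step 8**
Reactants: 17 methyl diazoacetate
Product: 18 methyl bromodiazoacetate
Conditions: NBS, DBU, CH2Cl2, 0 °C, 5 min; cold filtration through silica; solution used at once
Reagents that add atoms: N‑bromosuccinimide, O=C1CCC(=O)N1Br
Why: Electrophilic bromination at the diazo carbon followed by deprotonation with DBU is the established preparation of halodiazoacetates.

**Step 9**
Reactants: 15 (2R,3R)‑3‑(TBSO‑methyl)‑2‑methyl‑2,3‑dihydrofuran; 18 methyl bromodiazoacetate
Product: 21 methyl (5R,6R)‑5‑(TBSO‑methyl)‑2‑methoxy‑6‑methyl‑5,6‑dihydro‑2H‑pyran‑3‑carboxylate, via bromocyclopropane 19 (not isolated), via allyl oxocarbenium bromide 20 (not isolated)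
Conditions: Rh2(esp)2 (1 mol %; esp = α,α,α′,α′‑tetramethyl‑1,3‑benzenedipropionate), slow addition of 18 (1.5 equiv), CH2Cl2, 0 °C; then MeOH, 2,6‑lutidine, 0 °C → rt
Reagents that add atoms: methanol, CO
Why: Proposed new method: the carbene of divalent rhodium generated from 18 should cyclopropanate the electron‑rich enol‑ether C4=C5 bond of 15 to give 19, in which the ring‑oxygen lone pair and the bromide on the apex carbon are set up for a disrotatory two‑electron electrocyclic opening of the ring‑fusion bond (cyclopropyl‑to‑allyl cation), so that the five‑membered ring expands to the six‑membered allyl/oxocarbenium ion 20 with the ester‑bearing carbon inserted between the former alkene carbons. The closest known reactions are the ring expansion of glycals and 2,3‑dihydrofurans through their dihalocarbene adducts to 2‑alkoxy‑3‑halo dihydropyrans and oxepines, and the Ciamician–Dennstedt‑type expansion of indoles to quinoline‑3‑carboxylates with halodiazoacetates; the use of a halo(ester)carbene on a non‑aromatic cyclic enol ether is the untested element. The only ring that is closed is the transient cyclopropane (concerted [2+1] addition); the six‑membered ring is not closed but arises by cleavage of the bond shared by the two rings. Only a bromide syn to the five‑membered ring can leave, and this isomer is expected because the ester prefers the exo position, while an exo‑bromide isomer can epimerise through reversible heterolysis of the donor–acceptor O–C–C(CO2Me) bond. Methanol should capture 20 at the oxocarbenium carbon, the site of highest positive charge, which gives a new acetal centre that is not controlled (axial attack under the anomeric effect is expected) and is erased in step 11, whereas the two existing centres are not touched. The step needs cyclopropanation in preference to C–H insertion, secured by the nucleophilic enol ether, and capture by methanol in preference to proton loss to a 2H‑pyran, secured by excess methanol buffered with 2,6‑lutidine.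

**Step 10**
Reactants: 22 2‑(3,4‑dihydroxyphenyl)ethyl acetate (hydroxytyrosol acetate)
Product: 23 2‑[3,4‑bis(TBSO)phenyl]ethyl acetate
Conditions: TBSCl (2.4 equiv), imidazole, DMF, rt
Reagents that add atoms: tert‑butyldimethylsilyl chloride, CC(C)(C)[Si](C)(C)Cl
Why: Standard silylation of both phenols, which leaves the acetate untouched.

**Step 11**
Reactants: 23 2‑[3,4‑bis(TBSO)phenyl]ethyl acetate; 21 methyl (5R,6R)‑5‑(TBSO‑methyl)‑2‑methoxy‑6‑methyl‑5,6‑dihydro‑2H‑pyran‑3‑carboxylate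
Product: 26 methyl (2R,3R,4S)‑4‑{2‑[2‑(3,4‑bis(TBSO)phenyl)ethoxy]‑2‑oxoethyl}‑3‑(TBSO‑methyl)‑2‑methyl‑3,4‑dihydro‑2H‑pyran‑5‑carboxylate, via lithium enolate 24 (not isolated), via Michael adduct enolate 25 (not isolated)
Conditions: 23 (1.5 equiv), LDA (LiN(i‑Pr)2), THF, −78 °C; then 21, −78 → −30 °C; AcOH, −78 °C
Reagents that add atoms: none
Why: Michael addition of the lithium ester enolate to the unsaturated ester followed by E1cB loss of the axial methoxide (overall SN2′ on a Morita–Baylis–Hillman‑type allylic acetal) moves the double bond into the enol‑ether position, and the enolate should add to C4 on the face anti to the neighbouring pseudo‑equatorial CH2OTBS group, which sets the 3,4‑trans relation (4S).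

**Step 12**
Reactants: 26 methyl (2R,3R,4S)‑4‑{2‑[2‑(3,4‑bis(TBSO)phenyl)ethoxy]‑2‑oxoethyl}‑3‑(TBSO‑methyl)‑2‑methyl‑3,4‑dihydro‑2H‑pyran‑5‑carboxylate
Product: 27 methyl (2R,3R,4S)‑4‑{2‑[2‑(3,4‑dihydroxyphenyl)ethoxy]‑2‑oxoethyl}‑3‑(hydroxymethyl)‑2‑methyl‑3,4‑dihydro‑2H‑pyran‑5‑carboxylate
Conditions: TBAF, AcOH (1:1), THF, 0 °C → rt, under argon
Reagents that add atoms: none
Why: Buffered fluoride should cleave the two aryl and the primary alkyl silyl ethers under non‑basic conditions that leave the vinylogous carbonate, both esters and the catechol intact.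

**Compound list**

1 | (4S)‑4‑benzyl‑1,3‑oxazolidin‑2‑one | O=C1N[C@@H](Cc2ccccc2)CO1 | starting material
2 | pent‑4‑enoyl chloride | C=CCCC(Cl)=O | starting material
3 | N‑lithio (4S)‑4‑benzyl‑1,3‑oxazolidin‑2‑one (formed in the flask) | [Li]N1[C@@H](Cc2ccccc2)COC1=O | intermediate
4 | (4S)‑4‑benzyl‑3‑(pent‑4‑enoyl)‑1,3‑oxazolidin‑2‑one | C=CCCC(=O)N1C(=O)OC[C@@H]1Cc1ccccc1 | intermediate
5 | acetaldehyde | CC=O | starting material
6 | Z‑dibutylboron enolate of 4 (formed in the flask) | C=CC/C=C(\OB(CCCC)CCCC)N1C(=O)OC[C@@H]1Cc1ccccc1 | intermediate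
7 | dibutylboron aldolate of 8 (formed in the flask) | C[C@@H](OB(CCCC)CCCC)[C@H](CC=C)C(=O)N1C(=O)OC[C@@H]1Cc1ccccc1 | intermediate
8 | (4S)‑4‑benzyl‑3‑[(2S,3R)‑3‑hydroxy‑2‑(prop‑2‑en‑1‑yl)butanoyl]‑1,3‑oxazolidin‑2‑one | C[C@@H](O)[C@H](CC=C)C(=O)N1C(=O)OC[C@@H]1Cc1ccccc1 | intermediate
9 | (2R,3R)‑2‑(prop‑2‑en‑1‑yl)butane‑1,3‑diol | C[C@@H](O)[C@H](CC=C)CO | intermediate
10 | (2R,3R)‑3‑({[tert‑butyl(dimethyl)silyl]oxy}methyl)hex‑5‑en‑2‑ol | C[C@@H](O)[C@H](CC=C)CO[Si](C)(C)C(C)(C)C | intermediate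
11 | (2R,3R)‑3‑(TBSO‑methyl)‑4‑(1,2,4‑trioxolan‑3‑yl)butan‑2‑ol, secondary ozonide (formed in the flask) | C[C@@H](O)[C@H](CC1OCOO1)CO[Si](C)(C)C(C)(C)C | intermediate
12 | (3R,4R)‑3‑(TBSO‑methyl)‑4‑hydroxypentanal (formed in the flask) | C[C@@H](O)[C@H](CC=O)CO[Si](C)(C)C(C)(C)C | intermediate
13 | (4R,5R)‑4‑({[tert‑butyl(dimethyl)silyl]oxy}methyl)‑5‑methyloxolan‑2‑ol, both anomers | C[C@H]1OC(O)C[C@@H]1CO[Si](C)(C)C(C)(C)C | intermediate
14 | (4R,5R)‑4‑(TBSO‑methyl)‑5‑methyloxolan‑2‑yl methanesulfonate (formed in the flask) | C[C@H]1OC(OS(C)(=O)=O)C[C@@H]1CO[Si](C)(C)C(C)(C)C | intermediate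
15 | (2R,3R)‑3‑({[tert‑butyl(dimethyl)silyl]oxy}methyl)‑2‑methyl‑2,3‑dihydrofuran (trans) | C[C@H]1OC=C[C@@H]1CO[Si](C)(C)C(C)(C)C | intermediate
16 | methyl glycinate hydrochloride | COC(=O)CN.Cl | starting material
17 | methyl diazoacetate | COC(=O)C=[N+]=[N-] | intermediate
18 | methyl bromodiazoacetate | COC(=O)C(Br)=[N+]=[N-] | intermediate
19 | methyl (3R,4R)‑6‑bromo‑4‑(TBSO‑methyl)‑3‑methyl‑2‑oxabicyclo[3.1.0]hexane‑6‑carboxylate (formed in the flask) | COC(=O)C1(Br)C2O[C@H](C)[C@@H](CO[Si](C)(C)C(C)(C)C)C12 | intermediate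
20 | (2R,3R)‑3‑(TBSO‑methyl)‑5‑(methoxycarbonyl)‑2‑methyl‑2,3‑dihydropyrylium bromide, allyl/oxocarbenium ion pair (formed in the flask) | COC(=O)C1=C[C@H](CO[Si](C)(C)C(C)(C)C)[C@@H](C)[O+]=C1.[Br-] | intermediate
21 | methyl (5R,6R)‑5‑({[tert‑butyl(dimethyl)silyl]oxy}methyl)‑2‑methoxy‑6‑methyl‑5,6‑dihydro‑2H‑pyran‑3‑carboxylate, both epimers at C2 | COC(=O)C1=C[C@H](CO[Si](C)(C)C(C)(C)C)[C@@H](C)OC1OC | intermediate
22 | 2‑(3,4‑dihydroxyphenyl)ethyl acetate | CC(=O)OCCc1ccc(O)c(O)c1 | starting material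
23 | 2‑(3,4‑bis{[tert‑butyl(dimethyl)silyl]oxy}phenyl)ethyl acetate | CC(=O)OCCc1ccc(O[Si](C)(C)C(C)(C)C)c(O[Si](C)(C)C(C)(C)C)c1 | intermediate
24 | lithium enolate of 23 (formed in the flask) | [Li]OC(=C)OCCc1ccc(O[Si](C)(C)C(C)(C)C)c(O[Si](C)(C)C(C)(C)C)c1 | intermediate
25 | lithium ester enolate of the Michael adduct of 24 to 21 (formed in the flask) | COC(O[Li])=C1C(OC)O[C@H](C)[C@@H](CO[Si](C)(C)C(C)(C)C)[C@@H]1CC(=O)OCCc1ccc(O[Si](C)(C)C(C)(C)C)c(O[Si](C)(C)C(C)(C)C)c1 | intermediate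
26 | methyl (2R,3R,4S)‑4‑{2‑[2‑(3,4‑bis{[tert‑butyl(dimethyl)silyl]oxy}phenyl)ethoxy]‑2‑oxoethyl}‑3‑({[tert‑butyl(dimethyl)silyl]oxy}methyl)‑2‑methyl‑3,4‑dihydro‑2H‑pyran‑5‑carboxylate | COC(=O)C1=CO[C@H](C)[C@@H](CO[Si](C)(C)C(C)(C)C)[C@@H]1CC(=O)OCCc1ccc(O[Si](C)(C)C(C)(C)C)c(O[Si](C)(C)C(C)(C)C)c1 | intermediate
27 | methyl (2R,3R,4S)‑4‑{2‑[2‑(3,4‑dihydroxyphenyl)ethoxy]‑2‑oxoethyl}‑3‑(hydroxymethyl)‑2‑methyl‑3,4‑dihydro‑2H‑pyran‑5‑carboxylate (2‑Me, 3‑CH2OH and 4‑CH2CO2R all trans) | COC(=O)C1=CO[C@H](C)[C@@H](CO)[C@@H]1CC(=O)OCCc1ccc(O)c(O)c1 | target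

**Step count and risks**

Total: 12 steps. Longest linear sequence: 9 steps (steps 1–6, 9, 11, 12).

Most likely to fail:

1. Step 9. The cyclopropane may form with the bromide anti to the ring and then fail to open, the ring‑expanded cation may lose a proton to give a 2H‑pyran, or the carbene may dimerise before it meets the enol ether. The fallback uses known chemistry, sets out from 15 and returns at 21. Dibromocarbene (CHBr3, KOt‑Bu, hexane, −20 → 0 °C) should add to the enol ether to give (3R,4R)‑6,6‑dibromo‑4‑(TBSO‑methyl)‑3‑methyl‑2‑oxabicyclo[3.1.0]hexane F1. Heating with K2CO3 in MeOH should open the ring‑fusion bond with loss of bromide and give the ring‑expanded bromo acetal (5R,6R)‑3‑bromo‑5‑(TBSO‑methyl)‑2‑methoxy‑6‑methyl‑5,6‑dihydro‑2H‑pyran F2. Methoxycarbonylation of the vinyl bromide (PdCl2(PPh3)2, CO 1 atm, MeOH, Et3N, DMF, 70 °C) should then give 21.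

2. Step 11. Conjugate addition at the hindered β‑carbon may be slow, so that γ‑deprotonation with 1,4‑elimination of methanol competes, the released lithium methoxide may transesterify the aryl‑ethyl ester, or the facial selectivity at C4 may be poor. The fallback replaces the basic enolate by a soft malonate; it sets out from 23 and 21 and returns at 26. Reduction of 23 (i‑Bu2AlH, CH2Cl2, −78 °C) should give 2‑[3,4‑bis(TBSO)phenyl]ethanol F3. Esterification with 3‑(allyloxy)‑3‑oxopropanoic acid (DCC, DMAP, CH2Cl2) should give allyl 2‑[3,4‑bis(TBSO)phenyl]ethyl malonate F4. Its sodium enolate (NaH, THF, 0 °C → rt) should add reversibly to 21 and expel methoxide to give methyl (2R,3R,4R)‑4‑{1‑[(allyloxy)carbonyl]‑2‑[2‑(3,4‑bis(TBSO)phenyl)ethoxy]‑2‑oxoethyl}‑3‑(TBSO‑methyl)‑2‑methyl‑3,4‑dihydro‑2H‑pyran‑5‑carboxylate F5 (the descriptor at C4 changes by priority only). Deallylation (Pd(PPh3)4, morpholine, THF, rt) should give the malonic half acid F6, which should lose CO2 on warming in toluene to give 26.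

3. Step 6. The mesylate may collapse to the anomeric chloride without eliminating, or the acid‑labile and fairly volatile enol ether may hydrate or oligomerise during isolation. The fallback sets out from 13 and returns at 15. Acetalisation (MeOH, cat. pyridinium p‑toluenesulfonate) should give (2R,3R)‑3‑(TBSO‑methyl)‑5‑methoxy‑2‑methyloxolane F7. Treatment with TMSOTf and i‑Pr2NEt (CH2Cl2, −20 °C → rt) should ionise the acetal and remove the β‑proton under non‑aqueous basic conditions to give 15.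

**Further compounds**

F1 | step 9 | (3R,4R)‑6,6‑dibromo‑4‑({[tert‑butyl(dimethyl)silyl]oxy}methyl)‑3‑methyl‑2‑oxabicyclo[3.1.0]hexane | BrC1(Br)C2O[C@H](C)[C@@H](CO[Si](C)(C)C(C)(C)C)C12
F2 | step 9 | (5R,6R)‑3‑bromo‑5‑({[tert‑butyl(dimethyl)silyl]oxy}methyl)‑2‑methoxy‑6‑methyl‑5,6‑dihydro‑2H‑pyran | BrC1=C[C@H](CO[Si](C)(C)C(C)(C)C)[C@@H](C)OC1OC
F3 | step 11 | 2‑(3,4‑bis{[tert‑butyl(dimethyl)silyl]oxy}phenyl)ethanol | OCCc1ccc(O[Si](C)(C)C(C)(C)C)c(O[Si](C)(C)C(C)(C)C)c1
F4 | step 11 | allyl 2‑(3,4‑bis{[tert‑butyl(dimethyl)silyl]oxy}phenyl)ethyl malonate | C=CCOC(=O)CC(=O)OCCc1ccc(O[Si](C)(C)C(C)(C)C)c(O[Si](C)(C)C(C)(C)C)c1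
F5 | step 11 | methyl (2R,3R,4R)‑4‑{1‑[(allyloxy)carbonyl]‑2‑[2‑(3,4‑bis(TBSO)phenyl)ethoxy]‑2‑oxoethyl}‑3‑(TBSO‑methyl)‑2‑methyl‑3,4‑dihydro‑2H‑pyran‑5‑carboxylate | COC(=O)C1=CO[C@H](C)[C@@H](CO[Si](C)(C)C(C)(C)C)[C@@H]1C(C(=O)OCC=C)C(=O)OCCc1ccc(O[Si](C)(C)C(C)(C)C)c(O[Si](C)(C)C(C)(C)C)c1
F6 | step 11 | 3‑[2‑(3,4‑bis(TBSO)phenyl)ethoxy]‑2‑[(2R,3R,4R)‑3‑(TBSO‑methyl)‑5‑(methoxycarbonyl)‑2‑methyl‑3,4‑dihydro‑2H‑pyran‑4‑yl]‑3‑oxopropanoic acid | COC(=O)C1=CO[C@H](C)[C@@H](CO[Si](C)(C)C(C)(C)C)[C@@H]1C(C(O)=O)C(=O)OCCc1ccc(O[Si](C)(C)C(C)(C)C)c(O[Si](C)(C)C(C)(C)C)c1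
F7 | step 6 | (2R,3R)‑3‑({[tert‑butyl(dimethyl)silyl]oxy}methyl)‑5‑methoxy‑2‑methyloxolane | C[C@H]1OC(OC)C[C@@H]1CO[Si](C)(C)C(C)(C)C
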